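**Plan**

- Central ring numbering: C1(Me)=C2, C3 (ring A, the acylresorcinol), C4 (aroyl), C5 (ring B), C6H2. C4 is the ketone α-carbon and lies 1,4 to C1, so an O–C(=O) link from C1 to C4 is the CO2 of a 2-pyrone: it can be installed by cycloaddition and removed later through a β-keto acid.
- Retrosynthesis: cut the chalcone Cα=Cβ bond (aldol) and the ring A–acetyl bond, then C3–ring A with ring A taken back to cyclohexane-1,3-dione, then restore the C1–O–CO–C4 lactone from C4–H, and last cut C4–C5 and C1–C6 (3-aroyl-6-methyl-2-pyrone plus ring-B styrene).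
- Forward: the pyrone (carrying ring C) and the styrene close the carbocycle as a bridged lactone; palladium opens the lactone and joins the dione at C3; CO2 leaves; the dione ring is acetylated and aromatised to ring A; an aldol condensation adds the last aryl ring; the MOM groups come off.
- Stereochemistry: C5 and the bridge face come from the ligand-controlled endo cycloaddition; C3 from double inversion at palladium (cis to the departing carboxylate, hence trans to ring B); C4 from protonation of the enolate left by CO2, anti to the pseudoaxial C3 substituent; the E-enone from aldol dehydration.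

Key step: step 7

Abbreviations: MOM = methoxymethyl; ArC = 2,4-bis(methoxymethoxy)-3-(3-methylbut-2-en-1-yl)phenyl; ArB = 2,4-bis(methoxymethoxy)phenyl; C1–C6 in the Why lines are the central-ring atoms as numbered above.

Assumption: the facial sense that a copper(II) bis(oxazoline) complex imposes on a chelated 3-aroyl-2-pyrone is taken to follow that of 3-alkoxycarbonyl-2-pyrones; the (S,S) ligand is written, and its mirror image would be used if the opposite face is delivered.

**Route**

Step 1
Reactants: 1 2,4-dihydroxyacetophenone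
Product: 2 2,4-dihydroxy-3-prenylacetophenone
Conditions: prenyl bromide (1.0 equiv), 10% aq. KOH, 0 °C → rt
Reagents that add atoms: prenyl bromide (1-bromo-3-methylbut-2-ene), CC(C)=CCBr
Why: Phenoxide C-alkylation by the allylic bromide in water, where solvation of the phenoxide oxygens disfavours O-alkylation, is directed to C3, the carbon flanked by both oxygens; the C5 and O-prenyl isomers that this reaction type also gives are removed by chromatography.

Step 2
Reactants: 2 2,4-dihydroxy-3-prenylacetophenone
Product: 3 2,4-bis(methoxymethoxy)-3-prenylacetophenone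
Conditions: NaH (2.6 equiv), MOMCl (2.6 equiv), DMF, 0 °C → rt
Reagents that add atoms: chloromethyl methyl ether (MOMCl), COCCl
Why: Williamson-type alkylation of both phenoxides; sodium hydride is used because the 2-OH is hydrogen-bonded to the acetyl group and flanked by the prenyl chain.

Step 3
Reactants: 3 2,4-bis(methoxymethoxy)-3-prenylacetophenone
Product: 4 ethyl 3-ArC-3-oxopropanoate
Conditions: NaH (3 equiv), (EtO)2CO (5 equiv), THF, reflux; AcOH quench
Reagents that add atoms: diethyl carbonate, CCOC(=O)OCC
Why: Crossed Claisen condensation of the methyl ketone enolate with diethyl carbonate, driven by deprotonation of the β-ketoester formed; the MOM ether on O2 prevents closure to a 4-hydroxycoumarin.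

Step 4
Reactants: 4 ethyl 3-ArC-3-oxopropanoate; 5 but-3-yn-2-one
Product: 7 3-(ArC-carbonyl)-6-methyl-2H-pyran-2-one, via Michael adduct 6 (not isolated)
Conditions: 5 (1.2 equiv), Cs2CO3 (0.2 equiv), MeCN, 0 °C → rt, then 60 °C
Reagents that add atoms: none
Why: Base-catalysed Michael addition of the β-ketoester to the terminal ynone gives 6, whose vinylogous enolate oxygen then acylates on the ethyl ester (lactonisation with loss of ethanol), the classical 2-pyranone synthesis from acetylenic ketones and active-methylene esters, run under carbonate so that the MOM ethers survive.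

Step 5
Reactants: 8 2,4-dihydroxybenzaldehyde
Product: 9 2,4-bis(methoxymethoxy)benzaldehyde
Conditions: NaH (2.5 equiv), MOMCl (2.5 equiv), DMF, 0 °C → rt
Reagents that add atoms: chloromethyl methyl ether (MOMCl), COCCl
Why: Williamson-type alkylation of both phenoxides of a non-enolisable aldehyde, the strong base being needed for the chelated 2-OH.

Step 6
Reactants: 9 2,4-bis(methoxymethoxy)benzaldehyde
Product: 10 2,4-bis(methoxymethoxy)styrene
Conditions: Ph3PCH3Br (1.3 equiv), KOtBu (1.25 equiv), THF, 0 °C → rt
Reagents that add atoms: methyltriphenylphosphonium bromide, C[P+](c1ccccc1)(c1ccccc1)c1ccccc1.[Br-]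
Why: Wittig methylenation of an electron-rich, non-enolisable benzaldehyde with the unstabilised ylide.

Step 7
Reactants: 7 3-(ArC-carbonyl)-6-methyl-2H-pyran-2-one; 10 2,4-bis(methoxymethoxy)styrene
Product: 11 (1S,4S,8R)-4-(ArC-carbonyl)-8-ArB-1-methyl-2-oxabicyclo[2.2.2]oct-5-en-3-one (aryl endo)
Conditions: 10 (2 equiv), Cu(OTf)2 (10 mol%), (S,S)-t-Bu-BOX (11 mol%), 4 Å MS, CH2Cl2, −20 → 0 °C; work-up and chromatography below rt
Reagents that add atoms: none
Why: Copper(II) held between the lactone and ketone carbonyls of 7 lowers the pyrone LUMO, and the electron-rich styrene 10 adds across pyrone C3 and C6 in a concerted but asynchronous [4+2] in which its CH2 terminus bonds to the electrophilic C6 ahead of the benzylic carbon bonding to C3 (C1–C6 and C4–C5 of the target ring). The closest known reaction is the chiral-Lewis-acid-catalysed inverse-demand Diels–Alder reaction of 3-acyl- and 3-alkoxycarbonyl-2-pyrones with enol ethers and other electron-rich alkenes, which gives isolable bridged lactones. The only ring closed is the six-membered carbocycle (the cyclohexene of the target), formed by suprafacial cycloaddition onto one face of the pyrone, the lactone becoming the two-atom bridge. The bridgeheads C1 and C4 are fixed together by the pyrone face the alkene takes, which the tert-butyl groups of the ligand on the chelate are to select, and C8 is set by endo approach of the aryl group under the diene, which places it anti to the O–C(=O) bridge. The step needs regio-, peri-, endo and facial selectivity: the polarisation of the chelated pyrone (C6 most electrophilic) against the styrene (CH2 most nucleophilic) fixes the regiochemistry, two-point binding keeps the aroyl oxygen on copper and away from a hetero-Diels–Alder path, and the low temperature keeps CO2 in the adduct.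

Step 8
Reactants: 11 bridged lactone; 12 cyclohexane-1,3-dione
Product: 14 2-[(1S,5S,6R)-6-(ArC-carbonyl)-5-ArB-3-methylcyclohex-2-en-1-yl]-3-hydroxycyclohex-2-en-1-one, via β-keto acid 13 (not isolated)
Conditions: 12 (1.5 equiv), Et3N (2 equiv), Pd(PPh3)4 (5 mol%), degassed THF, 0 °C → rt; then 45 °C until CO2 evolution ends; pH 7 buffer work-up
Reagents that add atoms: none
Why: Tsuji–Trost allylic alkylation of a vinyl lactone: Pd(0) ionises the tertiary allylic C1–O bond anti to the carboxylate, the soft dione enolate attacks the less substituted allyl terminus C3 anti to palladium (double inversion, so the new C–C bond is cis to the C4 carboxylate and trans to ring B), and the β-keto carboxylate 13 then loses CO2 to an exocyclic enolate whose C3 substituent is held pseudoaxial by allylic 1,3-strain, so that protonation by Et3NH+ from the opposite face should set C4 with the aroyl group cis to the new ring and trans to ring B.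

Step 9
Reactants: 14 ketone with free dione ring
Product: 15 2-[(1S,5S,6R)-6-(ArC-carbonyl)-5-ArB-3-methylcyclohex-2-en-1-yl]-3-(methoxymethoxy)cyclohex-2-en-1-one
Conditions: MOMCl (1.3 equiv), iPr2NEt (2 equiv), CH2Cl2, 0 °C
Reagents that add atoms: chloromethyl methyl ether (MOMCl), COCCl
Why: O-alkylation of the vinylogous acid by the hard chloromethyl ether; the two carbonyls of the symmetric dione give the same vinylogous ester, and the amine base leaves C4 untouched.

Step 10
Reactants: 15 MOM vinylogous ester
Product: 16 6-acetyl derivative of 15 (written as its chelated enol)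
Conditions: LDA (1.1 equiv), THF, −78 °C; MeC(O)N(OMe)Me (1.5 equiv), −78 → −30 °C; aq. NH4Cl
Reagents that add atoms: N-methoxy-N-methylacetamide, CC(=O)N(C)OC
Why: Kinetic α′-deprotonation of the 3-alkoxyenone by LDA (the only other α-hydrogen, at C4, is tertiary and flanked by two ring-bearing carbons) followed by C-acylation with the Weinreb amide, whose stable tetrahedral adduct prevents proton exchange with the acidic product.

Step 11
Reactants: 16 acetylated vinylogous ester
Product: 17 1-[3-[(1S,5S,6R)-6-(ArC-carbonyl)-5-ArB-3-methylcyclohex-2-en-1-yl]-2-hydroxy-4-(methoxymethoxy)phenyl]ethan-1-one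
Conditions: DDQ (1.1 equiv), 1,4-dioxane, rt
Reagents that add atoms: none
Why: Quinone dehydrogenation: the enolised β-diketone is a 1-hydroxycyclohexa-1,3-diene that gives up hydride from its ring CH2–CH2 unit and aromatises to the o-hydroxyacetophenone, one equivalent at room temperature sparing the allylic C–H bonds.

Step 12
Reactants: 17 ring-A acetophenone; 9 2,4-bis(methoxymethoxy)benzaldehyde
Product: 18 hepta-MOM chalcone (E)
Conditions: 9 (1.2 equiv), 50% aq. KOH (10 equiv), EtOH, 0 °C → rt; dil. HCl to pH 5
Reagents that add atoms: none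
Why: Claisen–Schmidt condensation of the methyl ketone with the non-enolisable aldehyde, E1cB dehydration giving the E-enone; the other ketone has only a tertiary α-hydrogen and cannot condense, and C4 is expected to hold because its enolate would be a strained, fully substituted exocyclic enolate.

Step 13
Reactants: 18 hepta-MOM chalcone
Product: 19 target (CNP0186421.2)
Conditions: 3 M aq. HCl–MeOH (1:6), rt → 40 °C, argon
Reagents that add atoms: none
Why: Acid-catalysed acetal exchange to methanol cleaves all seven MOM ethers; the mild temperature and short time are chosen to stay ahead of chroman, flavanone and ketal formation.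

**Compound list**

1 | 1-(2,4-dihydroxyphenyl)ethan-1-one | CC(=O)c1ccc(O)cc1O | starting material
2 | 1-[2,4-dihydroxy-3-(3-methylbut-2-en-1-yl)phenyl]ethan-1-one | CC(=O)c1ccc(O)c(CC=C(C)C)c1O | intermediate
3 | 1-[2,4-bis(methoxymethoxy)-3-(3-methylbut-2-en-1-yl)phenyl]ethan-1-one | CC(=O)c1ccc(OCOC)c(CC=C(C)C)c1OCOC | intermediate
4 | ethyl 3-[2,4-bis(methoxymethoxy)-3-(3-methylbut-2-en-1-yl)phenyl]-3-oxopropanoate | CCOC(=O)CC(=O)c1ccc(OCOC)c(CC=C(C)C)c1OCOC | intermediate
5 | but-3-yn-2-one | CC(=O)C#C | starting material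
6 | ethyl (E)-2-[2,4-bis(methoxymethoxy)-3-(3-methylbut-2-en-1-yl)benzoyl]-5-oxohex-3-enoate (not isolated; C2 racemic and labile, left unmarked) | CCOC(=O)C(/C=C/C(C)=O)C(=O)c1ccc(OCOC)c(CC=C(C)C)c1OCOC | intermediate
7 | 3-[2,4-bis(methoxymethoxy)-3-(3-methylbut-2-en-1-yl)benzoyl]-6-methyl-2H-pyran-2-one | CC1=CC=C(C(=O)c2ccc(OCOC)c(CC=C(C)C)c2OCOC)C(=O)O1 | intermediate
8 | 2,4-dihydroxybenzaldehyde | O=Cc1ccc(O)cc1O | starting material
9 | 2,4-bis(methoxymethoxy)benzaldehyde | O=Cc1ccc(OCOC)cc1OCOC | intermediate
10 | 1-ethenyl-2,4-bis(methoxymethoxy)benzene | C=Cc1ccc(OCOC)cc1OCOC | intermediate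
11 | (1S,4S,8R)-4-[2,4-bis(methoxymethoxy)-3-(3-methylbut-2-en-1-yl)benzoyl]-8-[2,4-bis(methoxymethoxy)phenyl]-1-methyl-2-oxabicyclo[2.2.2]oct-5-en-3-one (aryl on C8 anti to the O2–C3 bridge) | O=C1O[C@]2(C)C=C[C@@]1(C(=O)c3ccc(OCOC)c(CC=C(C)C)c3OCOC)[C@@H](c4ccc(OCOC)cc4OCOC)C2 | intermediate
12 | cyclohexane-1,3-dione | O=C1CCCC(=O)C1 | starting material
13 | (1R,2R,6R)-1-[2,4-bis(methoxymethoxy)-3-(3-methylbut-2-en-1-yl)benzoyl]-6-[2,4-bis(methoxymethoxy)phenyl]-2-(2-hydroxy-6-oxocyclohex-1-en-1-yl)-4-methylcyclohex-3-ene-1-carboxylic acid (not isolated) | O=C(c1ccc(OCOC)c(CC=C(C)C)c1OCOC)[C@]2(C(=O)O)[C@@H](C3=C(O)CCCC3=O)C=C(C)C[C@@H]2c2ccc(OCOC)cc2OCOC | intermediate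
14 | 2-[(1S,5S,6R)-6-[2,4-bis(methoxymethoxy)-3-(3-methylbut-2-en-1-yl)benzoyl]-5-[2,4-bis(methoxymethoxy)phenyl]-3-methylcyclohex-2-en-1-yl]-3-hydroxycyclohex-2-en-1-one | O=C(c1ccc(OCOC)c(CC=C(C)C)c1OCOC)[C@H]2[C@@H](C3=C(O)CCCC3=O)C=C(C)C[C@@H]2c2ccc(OCOC)cc2OCOC | intermediate
15 | 2-[(1S,5S,6R)-6-[2,4-bis(methoxymethoxy)-3-(3-methylbut-2-en-1-yl)benzoyl]-5-[2,4-bis(methoxymethoxy)phenyl]-3-methylcyclohex-2-en-1-yl]-3-(methoxymethoxy)cyclohex-2-en-1-one | O=C(c1ccc(OCOC)c(CC=C(C)C)c1OCOC)[C@H]2[C@@H](C3=C(OCOC)CCCC3=O)C=C(C)C[C@@H]2c2ccc(OCOC)cc2OCOC | intermediate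
16 | 6-acetyl-2-[(1S,5S,6R)-6-[2,4-bis(methoxymethoxy)-3-(3-methylbut-2-en-1-yl)benzoyl]-5-[2,4-bis(methoxymethoxy)phenyl]-3-methylcyclohex-2-en-1-yl]-3-(methoxymethoxy)cyclohex-2-en-1-one, written as its hydrogen-bonded enol (C1–OH, C1=C6) | O=C(c1ccc(OCOC)c(CC=C(C)C)c1OCOC)[C@H]2[C@@H](C3=C(OCOC)CCC(C(C)=O)=C3O)C=C(C)C[C@@H]2c2ccc(OCOC)cc2OCOC | intermediate
17 | 1-[3-[(1S,5S,6R)-6-[2,4-bis(methoxymethoxy)-3-(3-methylbut-2-en-1-yl)benzoyl]-5-[2,4-bis(methoxymethoxy)phenyl]-3-methylcyclohex-2-en-1-yl]-2-hydroxy-4-(methoxymethoxy)phenyl]ethan-1-one | O=C(c1ccc(OCOC)c(CC=C(C)C)c1OCOC)[C@H]2[C@@H](c3c(OCOC)ccc(C(C)=O)c3O)C=C(C)C[C@@H]2c2ccc(OCOC)cc2OCOC | intermediate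
18 | (E)-3-[2,4-bis(methoxymethoxy)phenyl]-1-[3-[(1S,5S,6R)-6-[2,4-bis(methoxymethoxy)-3-(3-methylbut-2-en-1-yl)benzoyl]-5-[2,4-bis(methoxymethoxy)phenyl]-3-methylcyclohex-2-en-1-yl]-2-hydroxy-4-(methoxymethoxy)phenyl]prop-2-en-1-one | O=C(c1ccc(OCOC)c(CC=C(C)C)c1OCOC)[C@H]2[C@@H](c3c(OCOC)ccc(C(=O)/C=C/c4ccc(OCOC)cc4OCOC)c3O)C=C(C)C[C@@H]2c2ccc(OCOC)cc2OCOC | intermediate
19 | (E)-1-[3-[(1S,5S,6R)-6-[2,4-dihydroxy-3-(3-methylbut-2-en-1-yl)benzoyl]-5-(2,4-dihydroxyphenyl)-3-methylcyclohex-2-en-1-yl]-2,4-dihydroxyphenyl]-3-(2,4-dihydroxyphenyl)prop-2-en-1-one | CC(C)=CCc1c(O)ccc(C(=O)[C@H]2[C@@H](c3c(O)ccc(C(=O)/C=C/c4ccc(O)cc4O)c3O)C=C(C)C[C@@H]2c2ccc(O)cc2O)c1O | target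

**Step count and risks**

Total steps: 13. Longest linear sequence: 11 steps (steps 1–4 and 7–13, from 1 to 19).

Steps most likely to fail:

Step 8. Palladium must reach the alkene face that the endo aryl ring covers, so ionisation may be slow. The palladium-bound β-keto carboxylate can also lose CO2 before the dione arrives, and the enolate so formed collapses by elimination to a conjugated diene. Attack at the methyl-bearing allyl terminus or on the dione oxygen is a further loss. The fallback sets out from 11 and returns at 14. Lactone 11 is heated in toluene at about 100 °C, where cycloreversion expels CO2 and leaves the dienyl ketone F1. Cyclohexane-1,3-dione 12 is then added to the β-carbon (C3) of this dienone under catalytic DBU in THF (Michael addition), anti to ring B, which allylic strain against the aroyl group holds pseudoaxial. Protonation of the enolate as in step 8 gives 14.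

Step 7. The methyl group on pyrone C6 slows bond formation at the carbon that must become quaternary, the Lewis acid can oligomerise the electron-rich styrene, a hetero-cycloaddition through the aroyl enone can compete, and facial discrimination by the ligand may be poor. The fallback sets out from 7 and 10 and returns at 14. The two are combined without catalyst in CH2Cl2 at 10–12 kbar and room temperature, which should give the endo adduct as a racemate, 11 together with its mirror image, the enantiomeric lactone F2. Step 8 is then run with Pd2(dba)3 and one enantiomer of the DACH-phenyl bis(2-diphenylphosphinobenzamide) ligand as a kinetic resolution, in which 11 is ionised faster and carried on to 14 while F2 is left behind.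

Step 10. Acyl transfer from the amide to the hindered lithium enolate may be slow, and during that time the enolate can exchange protons with the γ-position or with C4–H, or simply return unchanged on work-up. The fallback sets out from 9 and 15 and returns at 18, bypassing steps 11 and 12 and the hydroxide of step 12. Aldehyde 9 is homologated with (triphenylphosphoranylidene)acetaldehyde (Wittig, toluene, 80 °C) to the (E)-enal F3. The lithium enolate of 15 (LDA, THF, −78 °C) is trapped by F3 in a fast 1,2-aldol addition to give the aldol adduct F4, a mixture at the two new carbons, both of which become trigonal afterwards. Dess–Martin periodinane oxidises the carbinol to the enolised β-diketone F5, and DDQ in dioxane aromatises F5 directly to 18.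

Further compounds
F1 | step 8 | [(6R)-6-[2,4-bis(methoxymethoxy)phenyl]-4-methylcyclohexa-1,3-dien-1-yl][2,4-bis(methoxymethoxy)-3-(3-methylbut-2-en-1-yl)phenyl]methanone | CC1=CC=C(C(=O)c2ccc(OCOC)c(CC=C(C)C)c2OCOC)[C@@H](c2ccc(OCOC)cc2OCOC)C1
F2 | step 7 | (1R,4R,8S)-4-[2,4-bis(methoxymethoxy)-3-(3-methylbut-2-en-1-yl)benzoyl]-8-[2,4-bis(methoxymethoxy)phenyl]-1-methyl-2-oxabicyclo[2.2.2]oct-5-en-3-one | O=C1O[C@@]2(C)C=C[C@]1(C(=O)c3ccc(OCOC)c(CC=C(C)C)c3OCOC)[C@H](c4ccc(OCOC)cc4OCOC)C2
F3 | step 10 | (E)-3-[2,4-bis(methoxymethoxy)phenyl]prop-2-enal | O=C/C=C/c1ccc(OCOC)cc1OCOC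
F4 | step 10 | 6-[(E)-3-[2,4-bis(methoxymethoxy)phenyl]-1-hydroxyprop-2-en-1-yl] derivative of 15 (diastereomer mixture at ring C6 and at the carbinol carbon, left unmarked) | O=C(c1ccc(OCOC)c(CC=C(C)C)c1OCOC)[C@H]2[C@@H](C3=C(OCOC)CCC(C(O)/C=C/c4ccc(OCOC)cc4OCOC)C3=O)C=C(C)C[C@@H]2c2ccc(OCOC)cc2OCOC
F5 | step 10 | 6-[(E)-3-[2,4-bis(methoxymethoxy)phenyl]prop-2-enoyl] derivative of 15, written as its hydrogen-bonded enol | O=C(c1ccc(OCOC)c(CC=C(C)C)c1OCOC)[C@H]2[C@@H](C3=C(OCOC)CCC(C(=O)/C=C/c4ccc(OCOC)cc4OCOC)=C3O)C=C(C)C[C@@H]2c2ccc(OCOC)cc2OCOC
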